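**Retrosynthetic overview**
- Feature: in target 12 (C1 carbonyl, C2=C3, C4, C5 carbinol, C6; chain C1'–C19') the tertiary C5–O bond of the single six-membered ring lies β to C1 through C6, which is the β-carbon of a 3-alkylcyclohex-2-enone.
- 12 ⇐ silyl ether 11 ⇐ ketone 8 by Saegusa dehydrogenation on the side remote from the carbinol (new C2=C3); 8 ⇐ β-hydroxy ketone 7.
- 7 ⇐ epoxy ketone 6 by reductive cleavage of the C6–O bond with SmI2; 6 ⇐ enone 5 by catalytic asymmetric nucleophilic epoxidation, which sets C5.
- 5 ⇐ nonadecylmagnesium bromide 2 + 3-ethoxycyclohex-2-enone 3 (Stork–Danheiser transposition).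
- Rings: the carbocycle is bought; the only ring made is the temporary oxirane (step 3), which is opened again in step 4.

Key step: step 3

Numbering: compounds 5–10 are numbered as ketones (C1 carbonyl, C3 bearing the chain); their C3 and C2 are C5 and C6 of the target.
Assumption: the quinine-derived amine salt is taken to give (2S,3S)-6; the sense of induction is not certain and is to be verified on 7 before scale-up, and the quinidine-derived pseudoenantiomer, which gives the mirror image, is used instead if required.

Step 1
Reactants: 1 1-bromononadecane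
Product: 2 nonadecylmagnesium bromide (THF solution, titrated and used directly)
Conditions: Mg turnings (1.3 equiv), I2 (cat.), THF, 50 °C
Reagents that add atoms: magnesium, [Mg]
Why: Magnesium inserts into the primary C–Br bond (Grignard reagent formation); warm THF keeps the waxy bromide dissolved and slow addition limits Wurtz coupling.

Step 2
Reactants: 2 nonadecylmagnesium bromide; 3 3-ethoxycyclohex-2-en-1-one
Product: 5 3-nonadecylcyclohex-2-en-1-one, via bromomagnesium alkoxide adduct 4 (not isolated)
Conditions: THF, 0 °C → rt; then 1 M aq HCl, rt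
Reagents that add atoms: water, O
Why: The Grignard reagent adds 1,2 to the carbonyl of the vinylogous ester, and aqueous acid then hydrolyses the enol ether and eliminates the tertiary hydroxyl (Stork–Danheiser transposition), so that the chain sits at C3 of the new enone, whose carbonyl oxygen comes from water while ethanol and the former carbonyl oxygen are lost.

Step 3
Reactants: 5 3-nonadecylcyclohex-2-en-1-one
Product: 6 (1S,6S)-6-nonadecyl-7-oxabicyclo[4.1.0]heptan-2-one [(2S,3S)-2,3-epoxy-3-nonadecylcyclohexan-1-one, cis-fused]
Conditions: 9-amino-9-deoxy-epi-quinine bis(trifluoroacetate) (10 mol%), 50% aq H2O2 (1.5 equiv), 1,4-dioxane, 50 °C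
Reagents that add atoms: hydrogen peroxide, OO
Why: The primary amine of the catalyst condenses with the C1 carbonyl of 5 to a ketiminium trifluoroacetate, which activates the C2=C3 bond so that H2O2, held by the protonated quinuclidine of the same catalyst, adds to C3 and forms the tertiary C3–O bond. The β-peroxy enamine formed in this way attacks the proximal peroxide oxygen through C2 with loss of water, closing the oxirane in a 3-exo-tet mode, and hydrolysis of the imine returns the amine. The closest known reaction type is the amine-salt-catalysed Weitz–Scheffer epoxidation of cyclic enones with H2O2, which includes 3-alkylcyclohex-2-enones. The configuration at C3 is set by the catalyst, which fixes the enone face approached by the hydroperoxide, and that at C2 follows from C3 because an oxirane can only be cis-fused to the six-membered ring. The step needs enantiofacial selectivity only, since 5 has one electrophilic alkene and no other stereocentre; the unbranched chain presents no more bulk at C3 than a small alkyl group, and iminium activation keeps conjugate addition ahead of Baeyer–Villiger oxidation.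

Step 4
Reactants: 6 (1S,6S)-6-nonadecyl-7-oxabicyclo[4.1.0]heptan-2-one
Product: 7 (S)-3-hydroxy-3-nonadecylcyclohexan-1-one
Conditions: SmI2 (2.5 equiv), THF/MeOH, −90 °C; pH 7 phosphate buffer
Reagents that add atoms: none
Why: Two single-electron transfers from divalent samarium through the ketyl cleave only the C2–O bond α to the carbonyl (Molander-type SmI2 reduction of an α,β-epoxy ketone), methanol protonates the enolate stage at −90 °C before elimination or retro-aldol opening can occur, and the C3–O bond and its configuration are untouched.

Step 5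
Reactants: 7 (S)-3-hydroxy-3-nonadecylcyclohexan-1-one
Product: 8 (S)-3-nonadecyl-3-(triethylsilyloxy)cyclohexan-1-one
Conditions: TESOTf (1.3 equiv), 2,6-lutidine (2.5 equiv), CH2Cl2, −78 → −20 °C
Reagents that add atoms: triethylsilyl trifluoromethanesulfonate, CC[Si](CC)(CC)OS(=O)(=O)C(F)(F)F
Why: A silyl triflate with 2,6-lutidine silylates even a hindered tertiary alcohol at low temperature (O-silylation), and the weak, non-nucleophilic base neither opens the aldol by retro-aldol reaction nor dehydrates it.

Step 6
Reactants: 8 (S)-3-nonadecyl-3-(triethylsilyloxy)cyclohexan-1-one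
Product: 10 (S)-triethyl{[1-nonadecyl-3-(trimethylsilyloxy)cyclohex-3-en-1-yl]oxy}silane, via lithium enolate 9 (not isolated)
Conditions: LDA (1.15 equiv), THF, −78 °C; then TMSCl/Et3N, −78 → 0 °C; cold aq NaHCO3, used crude
Reagents that add atoms: chlorotrimethylsilane, C[Si](C)(C)Cl
Why: LDA removes a proton kinetically from C6, the open α-methylene, and not from C2, which is shielded by the fully substituted C3, and chlorotrimethylsilane traps the enolate on oxygen (kinetic enolate formation and O-silylation); an enolate on the C6 side cannot expel the C3 silyloxy group.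

Step 7
Reactants: 10 (S)-triethyl{[1-nonadecyl-3-(trimethylsilyloxy)cyclohex-3-en-1-yl]oxy}silane
Product: 11 (S)-5-nonadecyl-5-(triethylsilyloxy)cyclohex-2-en-1-one
Conditions: Pd(OAc)2 (1.1 equiv), MeCN/CH2Cl2, rt
Reagents that add atoms: none
Why: Saegusa–Ito oxidation: divalent palladium adds to the enol silane at C6 and β-hydride elimination, possible only from C5, gives the C5=C6 enone (C2=C3 of the target) without touching the silyl ether or the stereocentre.

Step 8
Reactants: 11 (S)-5-nonadecyl-5-(triethylsilyloxy)cyclohex-2-en-1-one
Product: 12 (S)-5-hydroxy-5-nonadecylcyclohex-2-en-1-one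
Conditions: HF·pyridine, pyridine, THF, 0 °C → rt
Reagents that add atoms: none
Why: Buffered HF·pyridine cleaves the tertiary Si–O bond (fluoride-mediated desilylation) without forming a free alkoxide or a strongly acidic medium, so that retro-aldol opening and dehydration to a phenol are avoided and C5 keeps its configuration.

**Compound list**
1 | 1-bromononadecane | CCCCCCCCCCCCCCCCCCCBr | starting material
2 | nonadecylmagnesium bromide | CCCCCCCCCCCCCCCCCCC[Mg]Br | intermediate
3 | 3-ethoxycyclohex-2-en-1-one | CCOC1=CC(=O)CCC1 | starting material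
4 | bromomagnesium 3-ethoxy-1-nonadecylcyclohex-2-en-1-olate (racemic 1,2-adduct) | CCCCCCCCCCCCCCCCCCCC1(O[Mg]Br)CCCC(OCC)=C1 | intermediate
5 | 3-nonadecylcyclohex-2-en-1-one | CCCCCCCCCCCCCCCCCCCC1=CC(=O)CCC1 | intermediate
6 | (1S,6S)-6-nonadecyl-7-oxabicyclo[4.1.0]heptan-2-one | CCCCCCCCCCCCCCCCCCC[C@]12CCCC(=O)[C@H]1O2 | intermediate
7 | (S)-3-hydroxy-3-nonadecylcyclohexan-1-one | CCCCCCCCCCCCCCCCCCC[C@]1(O)CCCC(=O)C1 | intermediate
8 | (S)-3-nonadecyl-3-(triethylsilyloxy)cyclohexan-1-one | CCCCCCCCCCCCCCCCCCC[C@]1(O[Si](CC)(CC)CC)CCCC(=O)C1 | intermediate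
9 | lithium (S)-5-nonadecyl-5-(triethylsilyloxy)cyclohex-1-en-1-olate | CCCCCCCCCCCCCCCCCCC[C@]1(O[Si](CC)(CC)CC)CCC=C(O[Li])C1 | intermediate
10 | (S)-triethyl{[1-nonadecyl-3-(trimethylsilyloxy)cyclohex-3-en-1-yl]oxy}silane | CCCCCCCCCCCCCCCCCCC[C@]1(O[Si](CC)(CC)CC)CCC=C(O[Si](C)(C)C)C1 | intermediate
11 | (S)-5-nonadecyl-5-(triethylsilyloxy)cyclohex-2-en-1-one | CCCCCCCCCCCCCCCCCCC[C@]1(O[Si](CC)(CC)CC)CC=CC(=O)C1 | intermediate
12 | (S)-5-hydroxy-5-nonadecylcyclohex-2-en-1-one | CCCCCCCCCCCCCCCCCCC[C@]1(O)CC=CC(=O)C1 | target

Total step count: 8. Longest linear sequence: 8 steps (1 → 12).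

**Steps most likely to fail**

Step 3. The hydroperoxide addition may proceed with poor enantiofacial selectivity, or iminium formation may be too slow with the β,β-disubstituted, waxy enone. The fallback sets out from 5 and takes the stereocentre from a carbonyl reduction instead. Corey–Bakshi–Shibata reduction ((S)-2-methyl-CBS-oxazaborolidine, catecholborane, toluene, −78 °C), with the alkenyl arm acting as the large group, should give (R)-3-nonadecylcyclohex-2-en-1-ol F1. Hydroxyl-directed epoxidation (VO(acac)2, t-BuOOH, CH2Cl2, 0 °C) should deliver oxygen to the alkene face syn to the hydroxyl and give (1R,2R,3S)-2,3-epoxy-3-nonadecylcyclohexan-1-ol F2. Oxidation of the carbinol with Dess–Martin periodinane (NaHCO3, CH2Cl2) comes back to the route at 6.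

Step 6. Deprotonation may stray toward C2, followed by E1cB loss of the silanolate back to achiral 5, or regioisomeric enol silanes may form. The fallback sets out from 6, in which C2 is an oxirane CH that cannot be enolised. LDA then TMSCl in THF at −78 °C should give, through the lithium enolate of 6 on the C6 side F3, the enol silane trimethyl{[(1S,6S)-6-nonadecyl-7-oxabicyclo[4.1.0]hept-2-en-2-yl]oxy}silane F4. Saegusa–Ito oxidation with Pd(OAc)2 should give the epoxy enone (1S,6S)-6-nonadecyl-7-oxabicyclo[4.1.0]hept-3-en-2-one F5. SmI2 in THF/MeOH at −90 °C then cuts the C–O bond α to the carbonyl and comes back to the route at 12, with no silyl ether to remove.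

Step 8. Desilylation may be accompanied by β-elimination of the freed tertiary hydroxyl with tautomerisation to a phenol, or by retro-aldol ring opening. The fallback sets out from 7 and never protects the carbinol: direct dehydrogenation with IBX (2-iodoxybenzoic acid) and 4-methoxypyridine N-oxide in DMSO at rt. Because C3 of 7 carries no hydrogen, only the C5–C6 bond can be desaturated, and the product cannot be oxidised further to a dienone, so the reaction comes back to the route at 12. New compounds on this way: none F0.

**Further compounds**
F1 | step 3 | (R)-3-nonadecylcyclohex-2-en-1-ol | CCCCCCCCCCCCCCCCCCCC1=C[C@H](O)CCC1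
F2 | step 3 | (1R,2R,3S)-2,3-epoxy-3-nonadecylcyclohexan-1-ol (hydroxyl cis to the oxirane oxygen) | CCCCCCCCCCCCCCCCCCC[C@]12CCC[C@@H](O)[C@H]1O2
F3 | step 6 | lithium enolate of 6 on the C6 side (oxirane carbons configured as in 6) | CCCCCCCCCCCCCCCCCCC[C@]12CCC=C(O[Li])[C@H]1O2
F4 | step 6 | trimethyl{[(1S,6S)-6-nonadecyl-7-oxabicyclo[4.1.0]hept-2-en-2-yl]oxy}silane | CCCCCCCCCCCCCCCCCCC[C@]12CCC=C(O[Si](C)(C)C)[C@H]1O2
F5 | step 6 | (1S,6S)-6-nonadecyl-7-oxabicyclo[4.1.0]hept-3-en-2-one | CCCCCCCCCCCCCCCCCCC[C@]12CC=CC(=O)[C@H]1O2
F0 | step 8 | none | none
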